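## Retrosynthetic overview

- The strategy rests on ring C of the flavanone (O1–C2–C3–C4–C4a–C8a): the C4 ketone lies next to the C3–C4 bond, and C2, the only stereocentre, is a benzylic carbon bonded to O1.
- The C4 ketone is treated as a hydrolysed 4-silyloxy-2H-chromene. Its C3=C4 bond is cut by ring-closing metathesis, leading back to an aryl (S)-1-arylallyl ether with an ortho 1-silyloxyvinyl group. Ring C is the only ring formed, and it is formed last.
- The O1–C2 bond and the C2 configuration come from an iridium-catalysed branched allylic etherification of a ring A 2-hydroxyacetophenone with a 3,4-dimethoxycinnamyl carbonate.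
- The ring A ketone comes from phloroglucinol tris-MOM ether by two successive ortho-lithiations (geranyl bromide, then an acetyl donor) and chelation-controlled release of the one phenol para to the geranyl group.

Key step: step 8

Abbreviations: geranyl = (2E)-3,7-dimethylocta-2,6-dien-1-yl; MOM = methoxymethyl; TBS = tert-butyldimethylsilyl.

Assumption: the (Sa,Sc,Sc) enantiomer of the phosphoramidite is taken to deliver the (S)-configured branched ether. If a model run shows the opposite sense, the (Ra,Rc,Rc) ligand is used with no other change.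

## Route

Step 1
Reactants: 1 phloroglucinol (benzene-1,3,5-triol)
Product: 2 1,3,5-tris(methoxymethoxy)benzene
Conditions: NaH (3.6 equiv), MOMCl (3.6 equiv), DMF, 0 °C → rt
Reagents that add atoms: chloromethyl methyl ether (MOMCl), COCCl
Why: Threefold Williamson O-alkylation of the sodium phenoxide by the hard chloromethyl ether in DMF should give the symmetric tris-acetal, so no regiochemical question arises.

Step 2
Reactants: 2 1,3,5-tris(methoxymethoxy)benzene; 3 geranyl bromide [(2E)-1-bromo-3,7-dimethylocta-2,6-diene]
Product: 5 2-geranyl-1,3,5-tris(methoxymethoxy)benzene, via aryllithium 4 (not isolated)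
Conditions: n-BuLi (1.1 equiv), THF, 0 °C; then CuI (10 mol %), 3, −78 °C → rt
Reagents that add atoms: none
Why: Directed ortho-metalation at a C–H flanked by two coordinating OMOM groups gives 4, and copper-catalysed SN2 allylation at the primary CH2 of the allylic bromide should leave the (E)-trisubstituted alkene of the geranyl unit untouched; no stereocentre is formed.

Step 3
Reactants: 5 2-geranyl-1,3,5-tris(methoxymethoxy)benzene
Product: 8 1-[3-geranyl-2,4,6-tris(methoxymethoxy)phenyl]ethan-1-one, via aryllithium 6 (not isolated), via lithium hemiaminal 7 (not isolated)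
Conditions: n-BuLi (1.2 equiv), TMEDA, THF, −20 → 0 °C; then MeC(O)N(OMe)Me, −78 °C → rt; then H2O
Reagents that add atoms: N-methoxy-N-methylacetamide, CC(=O)N(C)OC
Why: A second directed ortho-metalation at one of the two equivalent remaining ring C–H bonds (each again between two OMOM groups, kinetically preferred over the benzylic–allylic CH2) followed by acylation with the N-methoxy-N-methylamide stops at the chelated tetrahedral adduct 7, which releases the methyl ketone only on aqueous quench, so over-addition is excluded.

Step 4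
Reactants: 8 1-[3-geranyl-2,4,6-tris(methoxymethoxy)phenyl]ethan-1-one
Product: 9 1-[3-geranyl-6-hydroxy-2,4-bis(methoxymethoxy)phenyl]ethan-1-one
Conditions: MgBr2·OEt2 (1.5 equiv), Et2O/CH2Cl2, 0 °C → rt; then H2O
Reagents that add atoms: none
Why: Chelation-controlled acetal cleavage: magnesium bridges the ketone oxygen and an ortho aryl-ether oxygen, which is possible only for the C6 OMOM group (next to ring hydrogen, able to lie in the ring plane) and not for the C2 OMOM group twisted out of plane by the geranyl chain, by analogy with the Lewis acid dealkylation of 2,3,4,6-tetraalkoxyacetophenones at the unflanked ortho oxygen; the liberated phenol then locks the carbonyl in a hydrogen bond, and the C4 OMOM group, which cannot chelate, stays.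

Step 5
Reactants: 10 (E)-3,4-dimethoxycinnamyl alcohol [(2E)-3-(3,4-dimethoxyphenyl)prop-2-en-1-ol]
Product: 11 (2E)-3-(3,4-dimethoxyphenyl)prop-2-en-1-yl methyl carbonate
Conditions: ClCO2Me, pyridine, CH2Cl2, 0 °C
Reagents that add atoms: methyl chloroformate, COC(=O)Cl
Why: Acylation of the primary allylic alcohol with a chloroformate gives the linear carbonate, whose ionisation with loss of CO2 and methoxide is the leaving-group chemistry the iridium catalyst needs.

Step 6
Reactants: 9 1-[3-geranyl-6-hydroxy-2,4-bis(methoxymethoxy)phenyl]ethan-1-one; 11 (2E)-3-(3,4-dimethoxyphenyl)prop-2-en-1-yl methyl carbonate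
Product: 13 1-[6-{[(1S)-1-(3,4-dimethoxyphenyl)prop-2-en-1-yl]oxy}-3-geranyl-2,4-bis(methoxymethoxy)phenyl]ethan-1-one, via lithium phenoxide 12 (not isolated)
Conditions: LiOt-Bu (1.0 equiv), THF, 0 °C; then 11 (1.2 equiv), [Ir(cod)Cl]2 (2 mol %), (Sa,Sc,Sc)-(1,1'-binaphthalene-2,2'-diyl) N,N-bis(1-phenylethyl)phosphoramidite (4 mol %, pre-activated with n-PrNH2), THF, rt
Reagents that add atoms: none
Why: Iridium-catalysed asymmetric allylic etherification: the cyclometalated iridium phosphoramidite ionises 11 to an allyl complex and the lithium phenoxide attacks the aryl-bearing terminus on the face left open by the ligand, which should give the branched ether and set C2 as S under catalyst control, while room temperature and work-up at full conversion limit re-ionisation of the product.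

Step 7
Reactants: 13 1-[6-{[(1S)-1-(3,4-dimethoxyphenyl)prop-2-en-1-yl]oxy}-3-geranyl-2,4-bis(methoxymethoxy)phenyl]ethan-1-one
Product: 15 tert-butyl{[1-(6-{[(1S)-1-(3,4-dimethoxyphenyl)prop-2-en-1-yl]oxy}-3-geranyl-2,4-bis(methoxymethoxy)phenyl)ethenyl]oxy}dimethylsilane, via potassium enolate 14 (not isolated)
Conditions: KN(SiMe3)2 (1.1 equiv), THF, −78 °C; then TBSCl (1.3 equiv), −78 → 0 °C
Reagents that add atoms: tert-butyldimethylsilyl chloride (TBSCl), CC(C)(C)[Si](C)(C)Cl
Why: Kinetic deprotonation of the only enolisable position (the acetyl CH3) and O-silylation of the potassium enolate give the silyl enol ether without any Lewis acid that could ionise the doubly activated C2–O bond or the MOM acetals, and the C2–H is far too weakly acidic to be touched, so the stereocentre is kept.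

Step 8
Reactants: 15 tert-butyl{[1-(6-{[(1S)-1-(3,4-dimethoxyphenyl)prop-2-en-1-yl]oxy}-3-geranyl-2,4-bis(methoxymethoxy)phenyl)ethenyl]oxy}dimethylsilane
Product: 16 (2S)-4-(tert-butyldimethylsilyloxy)-2-(3,4-dimethoxyphenyl)-6-geranyl-5,7-bis(methoxymethoxy)-2H-chromene
Conditions: second-generation Grubbs catalyst RuCl2(=CHPh)(PCy3)(H2IMes) (10 mol %), 1,4-benzoquinone (10 mol %), toluene (0.005 M), 60 °C, argon sparge
Reagents that add atoms: none
Why: This is ring-closing metathesis of an olefinic silyl enol ether, the oxygen counterpart of the known silyl enol ether–ene closure to 4-silyloxy-1,2-dihydroquinolines and of allyl aryl ether metathesis to 2H-chromenes. The benzylidene initiates at the monosubstituted vinyl group of 15, the resulting alkylidene adds across the 1,1-disubstituted enol ether by [2+2] to a ruthenacyclobutane, and cycloreversion releases 16 and Ru=CH2 while ethene is swept out. Ring C closes as a six-membered ring with both alkene carbons (C3 and C4) inside the ring, the fastest closure open to the alkylidene. No stereocentre is formed; C2 keeps its S configuration because neither the C2–H nor the C2–O bond takes part, and 1,4-benzoquinone suppresses ruthenium hydride migration of the allylic double bond that would erase it. The chemoselectivity needed among four alkenes is secured by substitution and proximity: the two trisubstituted geranyl alkenes react far more slowly than the terminal vinyl and enol ether pair held for six-ring closure, and high dilution disfavours cross-metathesis.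

Step 9
Reactants: 16 (2S)-4-(tert-butyldimethylsilyloxy)-2-(3,4-dimethoxyphenyl)-6-geranyl-5,7-bis(methoxymethoxy)-2H-chromene
Product: 18 (2S)-2-(3,4-dimethoxyphenyl)-6-geranyl-5,7-dihydroxychroman-4-one (CNP0268555.1), via flavanone bis-MOM ether 17 (not isolated)
Conditions: aq. HCl (ca. 1.5 M in the mixture), MeOH/THF, 0 → 40 °C
Reagents that add atoms: none
Why: Acid hydrolysis of the silyl enol ether by protonation at C3 gives the C4 ketone of 17, and acetal exchange with methanol then removes both MOM groups; C2 is not involved, and the mild temperature is chosen to keep the geranyl alkenes from cyclising onto the flanking phenols and the flavanone from opening to its chalcone.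

## Compound list

1 | phloroglucinol | Oc1cc(O)cc(O)c1 | starting material
2 | 1,3,5-tris(methoxymethoxy)benzene | COCOc1cc(OCOC)cc(OCOC)c1 | intermediate
3 | geranyl bromide | CC(C)=CCC/C(C)=C/CBr | starting material
4 | [2,4,6-tris(methoxymethoxy)phenyl]lithium (not isolated) | [Li]c1c(OCOC)cc(OCOC)cc1OCOC | intermediate
5 | 2-geranyl-1,3,5-tris(methoxymethoxy)benzene | COCOc1cc(OCOC)c(C/C=C(\C)CCC=C(C)C)c(OCOC)c1 | intermediate
6 | [3-geranyl-2,4,6-tris(methoxymethoxy)phenyl]lithium (not isolated) | [Li]c1c(OCOC)cc(OCOC)c(C/C=C(\C)CCC=C(C)C)c1OCOC | intermediate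
7 | lithium 1-[3-geranyl-2,4,6-tris(methoxymethoxy)phenyl]-1-[methoxy(methyl)amino]ethan-1-olate (not isolated) | CC(O[Li])(N(C)OC)c1c(OCOC)cc(OCOC)c(C/C=C(\C)CCC=C(C)C)c1OCOC | intermediate
8 | 1-[3-geranyl-2,4,6-tris(methoxymethoxy)phenyl]ethan-1-one | CC(=O)c1c(OCOC)cc(OCOC)c(C/C=C(\C)CCC=C(C)C)c1OCOC | intermediate
9 | 1-[3-geranyl-6-hydroxy-2,4-bis(methoxymethoxy)phenyl]ethan-1-one | CC(=O)c1c(O)cc(OCOC)c(C/C=C(\C)CCC=C(C)C)c1OCOC | intermediate
10 | (E)-3,4-dimethoxycinnamyl alcohol | COc1ccc(/C=C/CO)cc1OC | starting material
11 | (2E)-3-(3,4-dimethoxyphenyl)prop-2-en-1-yl methyl carbonate | COC(=O)OC/C=C/c1ccc(OC)c(OC)c1 | intermediate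
12 | lithium 2-acetyl-4-geranyl-3,5-bis(methoxymethoxy)phenoxide (not isolated) | CC(=O)c1c(O[Li])cc(OCOC)c(C/C=C(\C)CCC=C(C)C)c1OCOC | intermediate
13 | 1-[6-{[(1S)-1-(3,4-dimethoxyphenyl)prop-2-en-1-yl]oxy}-3-geranyl-2,4-bis(methoxymethoxy)phenyl]ethan-1-one | COc1ccc([C@H](C=C)Oc2cc(OCOC)c(C/C=C(\C)CCC=C(C)C)c(OCOC)c2C(C)=O)cc1OC | intermediate
14 | potassium enolate of 13 (not isolated) | COc1ccc([C@H](C=C)Oc2cc(OCOC)c(C/C=C(\C)CCC=C(C)C)c(OCOC)c2C(=C)O[K])cc1OC | intermediate
15 | tert-butyl{[1-(6-{[(1S)-1-(3,4-dimethoxyphenyl)prop-2-en-1-yl]oxy}-3-geranyl-2,4-bis(methoxymethoxy)phenyl)ethenyl]oxy}dimethylsilane | COc1ccc([C@H](C=C)Oc2cc(OCOC)c(C/C=C(\C)CCC=C(C)C)c(OCOC)c2C(=C)O[Si](C)(C)C(C)(C)C)cc1OC | intermediate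
16 | (2S)-4-(tert-butyldimethylsilyloxy)-2-(3,4-dimethoxyphenyl)-6-geranyl-5,7-bis(methoxymethoxy)-2H-chromene | COc1ccc([C@@H]2C=C(O[Si](C)(C)C(C)(C)C)c3c(cc(OCOC)c(C/C=C(\C)CCC=C(C)C)c3OCOC)O2)cc1OC | intermediate
17 | (2S)-2-(3,4-dimethoxyphenyl)-6-geranyl-5,7-bis(methoxymethoxy)chroman-4-one (not isolated) | COc1ccc([C@@H]2CC(=O)c3c(cc(OCOC)c(C/C=C(\C)CCC=C(C)C)c3OCOC)O2)cc1OC | intermediate
18 | (2S)-2-(3,4-dimethoxyphenyl)-6-[(2E)-3,7-dimethylocta-2,6-dien-1-yl]-5,7-dihydroxychroman-4-one | COc1ccc([C@@H]2CC(=O)c3c(cc(O)c(C/C=C(\C)CCC=C(C)C)c3O)O2)cc1OC | target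

## Step count and risks

Total steps: 9. Longest linear sequence: 8 (steps 1–4 and 6–9, from phloroglucinol); step 5 is a one-step branch.

Steps most likely to fail:

**Step 8.** The hindered, electron-rich 1,1-disubstituted enol ether may engage the alkylidene too slowly. Cross-metathesis at the isopropylidene end of the geranyl chain, or hydride-induced migration of the allylic double bond, could then take over. The fallback avoids metathesis: ring C is closed at O1–C2 and the stereocentre is set by conjugate addition. It sets out from 9. Condensation with N,N-dimethylformamide dimethyl acetal (toluene, 80 °C) should give the enaminone (E)-3-(dimethylamino)-1-[3-geranyl-6-hydroxy-2,4-bis(methoxymethoxy)phenyl]prop-2-en-1-one F1. Cyclisation with pyridinium p-toluenesulfonate (CH2Cl2, rt), with loss of dimethylamine, should give the chromone 6-geranyl-5,7-bis(methoxymethoxy)-4H-chromen-4-one F2. Rhodium-catalysed asymmetric 1,4-addition of 3,4-dimethoxyphenylboronic acid ([Rh(OH)(cod)]2 with the enantiomer of the electron-poor bisphosphine MeO-F12-BIPHEP that leads to the 2S series, CH2Cl2/H2O, rt) then comes back to the route at 17, which is taken through the acid treatment of step 9.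

**Step 6.** The product ether may re-ionise on the catalyst, since it carries an electron-rich aryl group on the allyl unit and an acyl-stabilised phenoxide as leaving group. That would erode both the branched-to-linear selectivity and the enantiomeric purity; attack by the chelated ortho-acyl phenoxide may also be sluggish. The fallback sets the stereocentre on a nucleophile that cannot leave again and makes the aryl ether bond by SN2 displacement. It sets out from 11. Iridium-catalysed allylic hydroxylation (KHCO3, [Ir(cod)Cl]2 with the antipodal (Ra,Rc,Rc) phosphoramidite, THF/H2O) should give the alcohol (1R)-1-(3,4-dimethoxyphenyl)prop-2-en-1-ol F3. Mitsunobu etherification of F3 with 9 (PPh3, diisopropyl azodicarboxylate, toluene, −20 °C) proceeds with inversion and comes back to the route at 13.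

**Step 4.** The magnesium reagent may not discriminate well enough between the two MOM groups ortho to the ketone, or cleavage may run on. The fallback differentiates the phenols by stepwise protection in their order of reactivity instead of by chelation-controlled cleavage. It sets out from 8.
- All three MOM groups are removed (HCl, MeOH, rt) to give the triol 1-[3-geranyl-2,4,6-trihydroxyphenyl]ethan-1-one F4.
- The para phenol, which is not hydrogen-bonded, is protected first (MOMCl, 1.0 equiv, i-Pr2NEt, CH2Cl2, 0 °C) to give the diol 1-[3-geranyl-2,6-dihydroxy-4-(methoxymethoxy)phenyl]ethan-1-one F5.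
- The bulky silyl chloride takes the ortho phenol next to ring hydrogen (TBSCl, imidazole, DMF) to give the silyl ether 1-[6-(tert-butyldimethylsilyloxy)-3-geranyl-2-hydroxy-4-(methoxymethoxy)phenyl]ethan-1-one F6.
- The remaining hindered phenol is capped (MOMCl, i-Pr2NEt, CH2Cl2, 40 °C) to give the ketone 1-[6-(tert-butyldimethylsilyloxy)-3-geranyl-2,4-bis(methoxymethoxy)phenyl]ethan-1-one F7.
- Buffered fluoride (TBAF, AcOH, THF, 0 °C) removes the silyl group and comes back to the route at 9.

## Further compounds

F1 | step 8 | (E)-3-(dimethylamino)-1-[3-geranyl-6-hydroxy-2,4-bis(methoxymethoxy)phenyl]prop-2-en-1-one | CN(C)/C=C/C(=O)c1c(O)cc(OCOC)c(C/C=C(\C)CCC=C(C)C)c1OCOC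
F2 | step 8 | 6-geranyl-5,7-bis(methoxymethoxy)-4H-chromen-4-one | O=c1ccoc2cc(OCOC)c(C/C=C(\C)CCC=C(C)C)c(OCOC)c12
F3 | step 6 | (1R)-1-(3,4-dimethoxyphenyl)prop-2-en-1-ol | COc1ccc([C@H](O)C=C)cc1OC
F4 | step 4 | 1-[3-geranyl-2,4,6-trihydroxyphenyl]ethan-1-one | CC(=O)c1c(O)cc(O)c(C/C=C(\C)CCC=C(C)C)c1O
F5 | step 4 | 1-[3-geranyl-2,6-dihydroxy-4-(methoxymethoxy)phenyl]ethan-1-one | CC(=O)c1c(O)cc(OCOC)c(C/C=C(\C)CCC=C(C)C)c1O
F6 | step 4 | 1-[6-(tert-butyldimethylsilyloxy)-3-geranyl-2-hydroxy-4-(methoxymethoxy)phenyl]ethan-1-one | CC(=O)c1c(O[Si](C)(C)C(C)(C)C)cc(OCOC)c(C/C=C(\C)CCC=C(C)C)c1O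
F7 | step 4 | 1-[6-(tert-butyldimethylsilyloxy)-3-geranyl-2,4-bis(methoxymethoxy)phenyl]ethan-1-one | CC(=O)c1c(O[Si](C)(C)C(C)(C)C)cc(OCOC)c(C/C=C(\C)CCC=C(C)C)c1OCOC
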